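**Retrosynthetic overview** (isoquinoline locants C1–C8a; naphthalene locants primed, as in 4,5-dimethoxy-7-methylnaphthalen-1-yl, so the biaryl bond is C5–C1')
1. Target 15 ← N–S cleavage of N-tosyl tetrahydroisoquinoline 14 ← N-sulfonyl Pictet–Spengler closure of the heterocycle (N2–C1 and C1–C8a, formaldehyde as C1) on the open-chain biaryl sulfonamide 12.
2. 12 ← one three-component Catellani reaction of 1-iodo-2,4-dimethoxybenzene 11, (S)-N-tosyl-2-methylaziridine 3 and naphthyl pinacol boronate 10, forming C4a–C4 (ortho C–H alkylation) and the biaryl bond C5–C1' (ipso Suzuki–Miyaura termination).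
3. Enabling feature: on the benzenoid ring of the isoquinoline, the biaryl carbon C5 lies between C6 (carrying OMe, a blocked ortho position) and C4a (carrying the sp3 carbon C4). This ortho-substituent/ipso-aryl/ortho-alkyl triad is the signature of ortho-alkylation/ipso-arylation of an ortho-substituted aryl iodide. C1 is an unsubstituted CH2 and C8a is ortho/para to the two OMe groups, so formaldehyde can close the heterocycle afterwards.
4. Boronate 10 ← triflate 9 ← naphthol 8 ← Diels–Alder reaction of 3-methoxy-5-methylbenzyne (from bromoarene 4) with 2-methoxyfuran 5, which builds the C1'–C4' ring with both oxygens in place. C3 comes from L-alaninol 1.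
5. Ring order: aziridine (temporary ring, opened in the key step); second naphthalene ring; benzenoid isoquinoline ring purchased; heterocyclic ring last.

Key step: step 5

Remark on the chemistry: the given SMILES defines only the C3 stereocentre (S) and leaves the hindered C5–C1' axis undefined, so the route controls C3 and is expected to give the target as a mixture of rotamers about that axis (atropo-diastereomers if rotation is slow), both of which correspond to the given structure.

**Step 1**
Reactants: 1 (S)-2-aminopropan-1-ol (L-alaninol)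
Product: 3 (S)-2-methyl-1-tosylaziridine, via N,O-ditosyl-L-alaninol 2 (not isolated)
Conditions: TsCl (2.2 equiv), KOH, CH2Cl2/H2O, 0 °C to rt
Reagents that add atoms: 4-methylbenzenesulfonyl chloride (TsCl), Cc1ccc(S(=O)(=O)Cl)cc1
Why: One-pot N,O-bis-sulfonylation followed by intramolecular SN2 (3-exo-tet) displacement of the primary tosylate by the sulfonamide anion (aziridination of a 1,2-amino alcohol); the stereocentre is not a reacting atom, so the (S) configuration of 1 is carried into 3.

**Step 2**
Reactants: 4 1-bromo-3-methoxy-5-methylbenzene; 5 2-methoxyfuran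
Product: 8 4,5-dimethoxy-7-methylnaphthalen-1-ol, via 3-methoxy-5-methylbenzyne 6 (not isolated), via oxabenzonorbornadiene ketal 7 (not isolated)
Conditions: LiN(iPr)2 (1.3 equiv), 5 (3 equiv), THF, −78 °C to rt; then 1 M HCl
Reagents that add atoms: none
Why: Ortho-lithiation between Br and OMe and loss of LiBr give aryne 6, whose Diels–Alder reaction with the electron-rich furan should run head-to-head (the nucleophilic C5 of the furan bonds to the aryne carbon remote from OMe), and the bridgehead ketal 7 then opens under acid to the 4-methoxy-1-naphthol (aryne [4+2] cycloaddition/ring-opening aromatization).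

**Step 3**
Reactants: 8 4,5-dimethoxy-7-methylnaphthalen-1-ol
Product: 9 4,5-dimethoxy-7-methylnaphthalen-1-yl trifluoromethanesulfonate
Conditions: Tf2O, pyridine, CH2Cl2, 0 °C
Reagents that add atoms: trifluoromethanesulfonic anhydride (Tf2O), O=S(=O)(OS(=O)(=O)C(F)(F)F)C(F)(F)F
Why: O-Sulfonylation of a phenol (triflation) turns the C1' oxygen into a leaving group; it is run directly on crude 8 because 4-methoxy-1-naphthols are easily oxidised.

**Step 4**
Reactants: 9 4,5-dimethoxy-7-methylnaphthalen-1-yl trifluoromethanesulfonate
Product: 10 2-(4,5-dimethoxy-7-methylnaphthalen-1-yl)-4,4,5,5-tetramethyl-1,3,2-dioxaborolane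
Conditions: B2pin2, PdCl2(dppf) (5 mol %), KOAc, 1,4-dioxane, 90 °C
Reagents that add atoms: bis(pinacolato)diboron (B2pin2), CC1(C)OB(OC1(C)C)B1OC(C)(C)C(C)(C)O1
Why: Miyaura borylation: oxidative addition of zerovalent palladium into the aryl triflate, acetate-assisted transmetalation with B2pin2 and reductive elimination give the aryl pinacol boronate.

**Step 5**
Reactants: 11 1-iodo-2,4-dimethoxybenzene; 3 (S)-2-methyl-1-tosylaziridine (1.5 equiv); 10 2-(4,5-dimethoxy-7-methylnaphthalen-1-yl)-4,4,5,5-tetramethyl-1,3,2-dioxaborolane (1.5 equiv)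
Product: 12 N-[(2S)-1-[2-(4,5-dimethoxy-7-methylnaphthalen-1-yl)-3,5-dimethoxyphenyl]propan-2-yl]-4-methylbenzenesulfonamide
Conditions: Pd(OAc)2 (10 mol %), P(2-furyl)3 (25 mol %), norbornene (2 equiv), K2CO3 (3 equiv), MeCN/H2O (20:1), 80 °C
Reagents that add atoms: none
Why: Zerovalent palladium inserts into the C–I bond of 11, norbornene carbopalladation and C–H palladation at the only free ortho position give the aryl-norbornyl palladacycle, which opens aziridine 3 by SN2 attack at its unsubstituted CH2 (oxidative addition to tetravalent palladium); reductive elimination forms C4a–C4, the now doubly ortho-substituted intermediate expels norbornene, and the resulting divalent arylpalladium at C5 is intercepted by boronate 10 (transmetalation, reductive elimination) to form the C5–C1' biaryl bond. The closest known reaction type is the Catellani ortho-C–H alkylation/ipso Suzuki–Miyaura termination of ortho-substituted aryl iodides, combined with the known use of N-sulfonyl aziridines as ortho-alkylating electrophiles in Catellani reactions. No ring is closed in this step (the aziridine ring is opened; the heterocycle is closed in step 6). No new stereocentre is created: C3 comes from 3 and is untouched because the palladacycle attacks the CH2 carbon and not the methyl-bearing carbon, while the biaryl axis forms without control. The step needs site-selectivity on the arene, secured by the C6 methoxy group, which blocks one ortho position and enforces single alkylation and norbornene extrusion; regioselective aziridine opening, secured by the steric difference between CH2 and CH(CH3); and chemoselective termination, favoured because the peri-hindered pinacol boronate should transmetalate slowly with the first arylpalladium iodide (norbornene insertion wins) while the sulfonamide nitrogen is a poor partner for C–N reductive elimination to an indoline under aqueous carbonate.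

**Step 6**
Reactants: 12 N-[(2S)-1-[2-(4,5-dimethoxy-7-methylnaphthalen-1-yl)-3,5-dimethoxyphenyl]propan-2-yl]-4-methylbenzenesulfonamide
Product: 14 (3S)-5-(4,5-dimethoxy-7-methylnaphthalen-1-yl)-6,8-dimethoxy-3-methyl-2-tosyl-1,2,3,4-tetrahydroisoquinoline, via N-sulfonyliminium ion 13 (not isolated)
Conditions: (CH2O)n (1.5 equiv), CF3CO2H, CH2Cl2, 0 °C to rt
Reagents that add atoms: formaldehyde (used as paraformaldehyde), C=O
Why: N-Sulfonyl Pictet–Spengler reaction: condensation with formaldehyde gives the N-sulfonyliminium ion, which is attacked (6-endo-trig) by C8a, the only free position ortho to the side chain and activated by the ortho C8 and para C6 methoxy groups; C1 becomes a CH2, so no stereocentre is formed and C3 is untouched.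

**Step 7**
Reactants: 14 (3S)-5-(4,5-dimethoxy-7-methylnaphthalen-1-yl)-6,8-dimethoxy-3-methyl-2-tosyl-1,2,3,4-tetrahydroisoquinoline
Product: 15 (3S)-5-(4,5-dimethoxy-7-methylnaphthalen-1-yl)-6,8-dimethoxy-3-methyl-1,2,3,4-tetrahydroisoquinoline
Conditions: SmI2 (added in portions until 14 is consumed), pyrrolidine, H2O, THF, rt
Reagents that add atoms: none
Why: Single-electron reductive cleavage of the sulfonamide N–S bond by SmI2 activated with amine and water (reductive desulfonylation) should free the secondary amine without touching the aryl methyl ethers, the benzylic C1–N bond or C3.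

**Compound list**
1 | (S)-2-aminopropan-1-ol (L-alaninol) | C[C@H](N)CO | starting material
2 | (S)-2-(4-methylbenzenesulfonamido)propyl 4-methylbenzenesulfonate (N,O-ditosyl-L-alaninol) | C[C@H](NS(=O)(=O)c1ccc(C)cc1)COS(=O)(=O)c1ccc(C)cc1 | intermediate
3 | (S)-2-methyl-1-(4-methylbenzenesulfonyl)aziridine | C[C@H]1CN1S(=O)(=O)c1ccc(C)cc1 | intermediate
4 | 1-bromo-3-methoxy-5-methylbenzene | COc1cc(C)cc(Br)c1 | starting material
5 | 2-methoxyfuran | COc1ccco1 | starting material
6 | 3-methoxy-5-methylbenzyne | COC1=CC(C)=CC#C1 | intermediate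
7 | 1,8-dimethoxy-6-methyl-1,4-dihydro-1,4-epoxynaphthalene (racemic) | COC12C=CC(O1)c1cc(C)cc(OC)c12 | intermediate
8 | 4,5-dimethoxy-7-methylnaphthalen-1-ol | COc1ccc(O)c2cc(C)cc(OC)c12 | intermediate
9 | 4,5-dimethoxy-7-methylnaphthalen-1-yl trifluoromethanesulfonate | COc1ccc(OS(=O)(=O)C(F)(F)F)c2cc(C)cc(OC)c12 | intermediate
10 | 2-(4,5-dimethoxy-7-methylnaphthalen-1-yl)-4,4,5,5-tetramethyl-1,3,2-dioxaborolane | COc1ccc(B2OC(C)(C)C(C)(C)O2)c2cc(C)cc(OC)c12 | intermediate
11 | 1-iodo-2,4-dimethoxybenzene | COc1ccc(I)c(OC)c1 | starting material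
12 | N-[(2S)-1-[2-(4,5-dimethoxy-7-methylnaphthalen-1-yl)-3,5-dimethoxyphenyl]propan-2-yl]-4-methylbenzenesulfonamide | C[C@H](NS(=O)(=O)c1ccc(C)cc1)Cc1cc(OC)cc(OC)c1-c1ccc(OC)c2c(OC)cc(C)cc12 | intermediate
13 | N-methylidene-N-[(2S)-1-[2-(4,5-dimethoxy-7-methylnaphthalen-1-yl)-3,5-dimethoxyphenyl]propan-2-yl]-4-methylbenzenesulfonamidium (N-sulfonyliminium ion) | C[C@H]([N+](=C)S(=O)(=O)c1ccc(C)cc1)Cc1cc(OC)cc(OC)c1-c1ccc(OC)c2c(OC)cc(C)cc12 | intermediate
14 | (3S)-5-(4,5-dimethoxy-7-methylnaphthalen-1-yl)-6,8-dimethoxy-3-methyl-2-(4-methylbenzenesulfonyl)-1,2,3,4-tetrahydroisoquinoline | C[C@H]1Cc2c(-c3ccc(OC)c4c(OC)cc(C)cc34)c(OC)cc(OC)c2CN1S(=O)(=O)c1ccc(C)cc1 | intermediate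
15 | (3S)-5-(4,5-dimethoxy-7-methylnaphthalen-1-yl)-6,8-dimethoxy-3-methyl-1,2,3,4-tetrahydroisoquinoline | COc1cc(OC)c(-c2ccc(OC)c3c(OC)cc(C)cc23)c2c1CN[C@@H](C)C2 | target

**Total step count:** 7
**Longest linear sequence:** 6 steps (steps 2, 3, 4, 5, 6, 7)

**Steps most likely to fail**

Step 5. The arylpalladium species may be terminated in the wrong order or by the wrong partner: Suzuki coupling before ortho-alkylation, or ring closure by C–N bond formation from the sulfonamide nitrogen after alkylation, if the hindered transmetalation is too slow. The fallback builds the heterocycle first and forms the biaryl bond by a plain cross-coupling; it sets out from compound 3 and comes back at compound 14 (compound 10 is used unchanged). Copper-catalysed opening of aziridine 3 at its CH2 carbon with commercial 3,5-(MeO)2C6H3MgCl (CuI cat., THF, −30 °C) should give N-[(2S)-1-(3,5-dimethoxyphenyl)propan-2-yl]-4-methylbenzenesulfonamide F1. Pictet–Spengler closure with (CH2O)n/CF3CO2H (the two ortho positions are equivalent) should give (3S)-6,8-dimethoxy-3-methyl-2-(4-methylbenzenesulfonyl)-1,2,3,4-tetrahydroisoquinoline F2. Bromination with NBS in MeCN at 0 °C is expected at C5, para to the C8 methoxy group and less crowded than C7 between the two methoxy groups, to give (3S)-5-bromo-6,8-dimethoxy-3-methyl-2-(4-methylbenzenesulfonyl)-1,2,3,4-tetrahydroisoquinoline F3. Suzuki–Miyaura coupling of this bromide with boronate 10 (Pd(OAc)2, SPhos, K3PO4, toluene/H2O, 100 °C) should then give compound 14, and step 7 follows as planned.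

Step 2. The aryne may be captured by diisopropylamine, the furan may be metalated, or the cycloaddition may run in the reversed orientation. The fallback builds the methyl-bearing ring onto a benzaldehyde that already carries the bromine and the methoxy group in a para relationship. It does not branch from a numbered compound: it replaces compounds 4 to 9, starts from commercial crotonic acid, Ph3P·HBr and 2-bromo-5-methoxybenzaldehyde, and comes back at compound 10. Addition of Ph3P·HBr to crotonic acid (melt, 130 °C) should give (1-carboxypropan-2-yl)triphenylphosphonium bromide F4. A Wittig reaction of its ylide (KOtBu, 2.2 equiv, THF) with 2-bromo-5-methoxybenzaldehyde should give 4-(2-bromo-5-methoxyphenyl)-3-methylbut-3-enoic acid F5. Cyclodehydration with Ac2O/NaOAc at reflux can only close onto the single free ortho position (next to OMe) and should give 5-bromo-8-methoxy-3-methylnaphthalen-1-yl acetate F6. Acetate cleavage and O-methylation (KOH, MeOH, then MeI) should give 1-bromo-4,5-dimethoxy-7-methylnaphthalene F7. Miyaura borylation of this bromide (B2pin2, PdCl2(dppf), KOAc, 1,4-dioxane, 90 °C) should give compound 10.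

Step 6. Formaldehyde-derived cations may attack the electron-rich naphthalene or C7 intermolecularly (over-alkylation, oligomerization) in competition with ring closure. The fallback closes the heterocycle through an acyl-derived electrophile that can only react intramolecularly; it sets out from compound 12 and comes back at compound 15, bypassing compounds 13 and 14 and step 7. Reductive N–S cleavage of 12 (SmI2, pyrrolidine, H2O, THF) should give (2S)-1-[2-(4,5-dimethoxy-7-methylnaphthalen-1-yl)-3,5-dimethoxyphenyl]propan-2-amine F8. N-Formylation with ethyl formate at reflux should give N-[(2S)-1-[2-(4,5-dimethoxy-7-methylnaphthalen-1-yl)-3,5-dimethoxyphenyl]propan-2-yl]formamide F9. Bischler–Napieralski cyclization (POCl3, MeCN, reflux) onto C8a should give (3S)-5-(4,5-dimethoxy-7-methylnaphthalen-1-yl)-6,8-dimethoxy-3-methyl-3,4-dihydroisoquinoline F10. Reduction of the C1=N bond with NaBH4 in MeOH creates no stereocentre and should give compound 15.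

**Further compounds**
F1 | step 5 | N-[(2S)-1-(3,5-dimethoxyphenyl)propan-2-yl]-4-methylbenzenesulfonamide | C[C@H](NS(=O)(=O)c1ccc(C)cc1)Cc1cc(OC)cc(OC)c1
F2 | step 5 | (3S)-6,8-dimethoxy-3-methyl-2-(4-methylbenzenesulfonyl)-1,2,3,4-tetrahydroisoquinoline | C[C@H]1Cc2cc(OC)cc(OC)c2CN1S(=O)(=O)c1ccc(C)cc1
F3 | step 5 | (3S)-5-bromo-6,8-dimethoxy-3-methyl-2-(4-methylbenzenesulfonyl)-1,2,3,4-tetrahydroisoquinoline | C[C@H]1Cc2c(Br)c(OC)cc(OC)c2CN1S(=O)(=O)c1ccc(C)cc1
F4 | step 2 | (1-carboxypropan-2-yl)triphenylphosphonium bromide | CC(CC(=O)O)[P+](c1ccccc1)(c1ccccc1)c1ccccc1.[Br-]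
F5 | step 2 | 4-(2-bromo-5-methoxyphenyl)-3-methylbut-3-enoic acid | COc1ccc(Br)c(C=C(C)CC(=O)O)c1
F6 | step 2 | 5-bromo-8-methoxy-3-methylnaphthalen-1-yl acetate | COc1ccc(Br)c2cc(C)cc(OC(C)=O)c12
F7 | step 2 | 1-bromo-4,5-dimethoxy-7-methylnaphthalene | COc1ccc(Br)c2cc(C)cc(OC)c12
F8 | step 6 | (2S)-1-[2-(4,5-dimethoxy-7-methylnaphthalen-1-yl)-3,5-dimethoxyphenyl]propan-2-amine | C[C@H](N)Cc1cc(OC)cc(OC)c1-c1ccc(OC)c2c(OC)cc(C)cc12
F9 | step 6 | N-[(2S)-1-[2-(4,5-dimethoxy-7-methylnaphthalen-1-yl)-3,5-dimethoxyphenyl]propan-2-yl]formamide | C[C@H](NC=O)Cc1cc(OC)cc(OC)c1-c1ccc(OC)c2c(OC)cc(C)cc12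
F10 | step 6 | (3S)-5-(4,5-dimethoxy-7-methylnaphthalen-1-yl)-6,8-dimethoxy-3-methyl-3,4-dihydroisoquinoline | C[C@H]1Cc2c(-c3ccc(OC)c4c(OC)cc(C)cc34)c(OC)cc(OC)c2C=N1
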